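## Structural features

- The target is an achiral, mirror-symmetric trimer: a central 2,4,6-trihydroxybutyrophenone ring whose two remaining ring carbons (C3 and C5) each carry a CH2 bridge to an identical outer ring.
- Each outer ring is a hexasubstituted benzene carrying, in ring order, the bridge, OH, butanoyl, OH, methyl and OMe. The methyl ether therefore lies para to the ketone, between the bridge carbon and the C-methyl carbon.
- There are no stereocentres, so no question of neighbouring stereocentres arises. Only the open-chain intermediates carry epimerisable centres, and these vanish on aromatisation.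
- Fragile features are the seven free phenols (easily oxidised as phenoxides) and the methylene bridges between phloroglucinol rings, which can exchange by retro-Friedel–Crafts or quinone-methide pathways in hot acid or alkali.
- The real difficulty is regiochemical: three fully substituted rings and nine ring oxygens, of which exactly one per outer ring must be methylated.
- The key step uses the 1,3,5-oxygenation of each outer ring. Its six ring carbons and the ketone carbon map onto C1–C7 of a methyl 4-methyl-3,5,7-trioxodecanoate: C1 is the carbinol carbon beside the bridge, C2 the bridge-bearing carbon, C3 the future OMe carbon, C4 the methyl-bearing carbon, C5 the second carbinol carbon, C6 the butanoyl-bearing carbon and C7 the ketone. One C6–C1 bond closes each ring.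

## Logic of the disconnections

**15 ⇒ 14.** The three O–benzyl bonds on the central ring are cut (protection added in the retro sense). The central hydroxyls must stay masked until the end, because free they would lactonise with the arms, compete in O-methylation and allow bridge exchange. This separates central from outer oxygens. The forward step must be neutral, which hydrogenolysis is.

**14 ⇒ 13.** The two O–CH3 bonds para to the outer ketones are cut. All three oxygens of each outer ring come from chain carbonyls as hydroxyls, so the methyl group has to be added after ring formation. The outer rings become plain C-methyl acylphloroglucinols. The forward step must pick the most acidic, non-chelated hydroxyl of each outer ring.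

**13 ⇒ 11 (through 12).** In each outer ring the bond between the butanoyl-bearing carbon and the carbinol carbon beside the bridge is cut. This retro-Claisen opens both hexasubstituted rings to two acyclic triketo ester arms attached through C2. The whole aromatic substitution problem becomes chain assembly. The forward step must favour C-acylation over aldol and lactone closure in both arms.

**11 ⇒ 9 + 10.** The C6–C7 bond of each chain is cut. In a diketo ester the terminal methyl ketone carbon is deprotonated last and is therefore the single most nucleophilic site. Four carbons per arm are removed as a purchased amide. The forward step needs two trianions in one molecule and a spectator ketone enolate that stays silent.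

**9 ⇒ 7 + 8.** The C4–C5 bond of each chain is cut. C4 is the only γ-carbon of the β-keto ester and already carries the methyl branch, so the position of that branch is fixed by construction. The forward step is a dianion acylation that must stop at the ketone.

**7 ⇒ 5 + 6.** The two CH2–C2 bonds are cut. C2 is the only doubly activated carbon of 6, so the point of attachment of each arm is unambiguous, and the central ring is used in both directions at once. The forward step must be a clean mono-C-alkylation at each benzylic carbon.

**5 ⇒ 4.** The two aryl–CH2Cl bonds are cut. The two open ring positions are each activated by three alkoxy groups, so a one-carbon electrophile enters there and nowhere else. The acid must be mild enough to spare the benzyl ethers.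

**4 ⇒ 3.** The three O–benzyl bonds are cut, giving the free triphenol. The forward step must alkylate oxygen, not ring carbon.

**3 ⇒ 1 + 2.** The aryl–carbonyl bond is cut: a Friedel–Crafts acylation of a symmetric triphenol, which must stop at mono-acylation.

## Other disconnections considered

**Alternative 1:** 

- **Cut:** on the central ring, the aryl–carbonyl bond of the butanoyl group and the aryl–oxygen bond of one adjacent hydroxyl.
- **Forward step:** fluoride would release a strained aryne from the ortho-silyl aryl triflate A2, which already carries both outer rings as benzyl and methyl ethers. Butanoic acid A3, as carboxylate, would add through oxygen to the aryne carbon next to a benzylic arm. The aryl anion so formed, beside a benzyloxy group, would take over the acyl group to give the ortho-hydroxyaryl ketone A1. One hydrogenolysis of six benzyl ethers would then lead to 15.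
- **In its favour:** the acyl group and its chelating hydroxyl arrive together and necessarily ortho. The inductive effect of the flanking benzyloxy group should send oxygen to the distal aryne carbon, which is the regiochemistry needed. No polyketone is handled.
- **Against it here:** the step forms no ring and only one C–C bond, so all three hexasubstituted rings and both bridges must exist beforehand. A2 needs a silyl group and a triflate on adjacent carbons of an already crowded ring. The aryl anion could simply be protonated by A3, stopping at the aryl ester. The aryne is flanked on both sides.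
- **Comparison:** on structure the chosen plan is stronger, because its key step creates the two most substituted rings. On mechanism the aryne route is kinetically controlled through a short-lived intermediate, whereas the Claisen folding is drawn to one product by aromatisation. On step economy the route to A2 would be clearly longer than the six steps to 11. The alternative is better on two points: one step after the key step instead of two, and no late site-selective O-methylation.

**Alternative 2:** 

- **Cut:** two bonds in each outer ring: bridge-bearing carbon to the oxygenated carbon beside the ketone-bearing carbon, and ketone-bearing carbon to the hydroxyl-bearing carbon beside the methyl group.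
- **Forward step:** the bis(silyl ketene acetal diene) A5 would react twice with 1-ethoxyhex-1-yn-3-one A6, as a Diels–Alder reaction or stepwise by conjugate addition and closure. The diene terminus carrying the central-ring methylene would bond to the ethoxy-bearing alkyne carbon and the acetal carbon to the acyl-bearing one. Loss of methanol would aromatise each adduct to give A4.
- **In its favour:** four C–C bonds and two rings form in one operation. Diene and ynone polarities match. The methoxy group is delivered by the diene.
- **Against it here:** A4 is not yet on the skeleton of 15. Its central ring lacks the butanoyl group, which would need a late Friedel–Crafts acylation between two benzyloxy groups in the presence of free outer phenols. Each outer ring carries an ethyl ether that must be cleaved beside a methyl ether. A6 is a push–pull alkyne and a weak dienophile. The reacting diene terminus bears the large arylmethyl group. A5 holds two moisture-sensitive ketene acetals of undefined double-bond geometry.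
- **Comparison:** on structure it equals the chosen plan in making both outer rings at once on a pre-formed central ring. It is better in bonds formed (four against two) and in fixing the methyl ether without a selective methylation. On mechanism both end in aromatisation, but a wrong first bond in the cycloaddition is not corrected, whereas wrong closures in the Claisen route are reversible. On step economy the gain of the key step would be spent on the extra acylation, the de-ethylation and the preparation of A5 and A6.

**Alternative 3:** 

- **Cut:** the central-ring bond between the butanoyl-bearing carbon and a neighbouring carbinol carbon.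
- **Forward step:** base would fold the 2,4-bis(arylmethyl) triketo ester A8 by attack of C6 on the ester carbon, closing the central ring as the free phloroglucinol A7. Hydrogenolysis of four benzyl ethers would give 15. A8 would come from two alkylations with the outer-ring benzylic bromide A9.
- **In its favour:** the reaction type is the same as in the chosen plan, so the mechanistic footing is equal. The outer ring is made once and used twice, an equal use of symmetry. The methyl ether is fixed on a simple monocyclic arene before coupling, and only one step follows the key step; on these two points it is better.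
- **Against it here:** the key step forms one ring and one bond instead of two of each. Both hexasubstituted outer rings must be made by stepwise aromatic substitution, including the same selective O-methylation, only earlier. A8 needs benzylation at C2 and C4 but not at C6 of a chain with three acidic sites, using a hindered electrophile. Its C4 carries a bulky arylmethyl group in place of methyl, which should slow enolisation and folding.
- **Comparison:** on structure the chosen plan applies the folding where it pays most, on the two unsymmetrical rings, and takes the simple central ring from a purchased arene. On mechanism the two are equal apart from the heavier substitution in A8. On step economy, about five steps to A9 plus chain assembly, folding and deprotection would be equal to or slightly longer than nine steps.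

Key step: step 7

**Remarks on the chemistry**

- Compounds 6, 8 and 10 are taken as purchased reagents. Intermediates 7, 9, 11 and 12 are handled as mixtures of diastereomers and keto–enol tautomers, all of which converge on aromatisation.
- The arms are grown from a simple β-keto ester by polyanion acylation. An unsymmetrical 3-oxoglutarate would offer two alkylation sites, and its enolised esters would quench a ketone enolate by proton transfer instead of being acylated.
- The one-carbon units are introduced with HCl, not HBr in acetic acid, to spare the benzyl ethers.

## Route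

**Step 1**
Reactants: 1 phloroglucinol; 2 butanoyl chloride
Product: 3 1-(2,4,6-trihydroxyphenyl)butan-1-one
Conditions: AlCl3 (3.5 equiv), PhNO2–CH2Cl2, 0 → 60 °C; aq. HCl
Reagents that add atoms: none
Why: Friedel–Crafts C-acylation of the strongly activated triphenol; the first acyl group, complexed to aluminium and chelated by its ortho hydroxyls, deactivates the ring enough to stop at the monoketone.

**Step 2**
Reactants: 3 1-(2,4,6-trihydroxyphenyl)butan-1-one
Product: 4 1-[2,4,6-tris(benzyloxy)phenyl]butan-1-one
Conditions: BnBr (3.6 equiv), K2CO3 (6 equiv), DMF, 70 °C
Reagents that add atoms: benzyl bromide, BrCc1ccccc1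
Why: Williamson ether synthesis on all three phenols; the dipolar aprotic solvent favours O- over ring C-benzylation and heat is needed for the last, chelated hydroxyl. Benzyl ethers withstand the strong bases of steps 4–7 and leave by neutral hydrogenolysis.

**Step 3**
Reactants: 4 1-[2,4,6-tris(benzyloxy)phenyl]butan-1-one
Product: 5 1-[2,4,6-tris(benzyloxy)-3,5-bis(chloromethyl)phenyl]butan-1-one
Conditions: (CH2O)n (6 equiv), HCl (4 M in dioxane), 1,4-dioxane, 15–25 °C
Reagents that add atoms: paraformaldehyde (formaldehyde unit), C=O; hydrogen chloride, Cl
Why: Blanc chloromethylation at the only two free ring positions, each ortho to two benzyloxy groups and para to the third. HCl at room temperature is chosen because HBr in acetic acid cleaves aryl benzyl ethers, and the fully substituted product cannot alkylate itself.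

**Step 4**
Reactants: 5 1-[2,4,6-tris(benzyloxy)-3,5-bis(chloromethyl)phenyl]butan-1-one; 6 methyl 3-oxopentanoate
Product: 7 dimethyl 2,2'-{[2,4,6-tris(benzyloxy)-5-butanoyl-1,3-phenylene]bis(methylene)}bis(3-oxopentanoate)
Conditions: 6 (6 equiv), NaH (5.5 equiv), NaI (0.2 equiv), THF–DMF, 0 → 25 °C
Reagents that add atoms: none
Why: Twofold C-alkylation of the sodium enolate of a β-keto ester by an activated benzylic chloride with iodide catalysis. Only C2 of 6 is doubly activated, so each arm is attached at the right carbon, and the excess of 6 suppresses double alkylation of one keto ester.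

**Step 5**
Reactants: 7 dimethyl 2,2'-{[2,4,6-tris(benzyloxy)-5-butanoyl-1,3-phenylene]bis(methylene)}bis(3-oxopentanoate); 8 N-methoxy-N-methylacetamide
Product: 9 dimethyl 2,2'-{[2,4,6-tris(benzyloxy)-5-butanoyl-1,3-phenylene]bis(methylene)}bis(4-methyl-3,5-dioxohexanoate)
Conditions: LiN(iPr)2 (5.3 equiv), THF, −78 → 0 °C; 8 (2.4 equiv), −78 → −20 °C; cold 1 M HCl
Reagents that add atoms: none
Why: γ-Acylation of a β-keto ester dianion: each arm is deprotonated at C2 and then at the ethyl CH2 (one more equivalent of base is taken up by the hindered aryl ketone), and the more basic γ-carbanion attacks the Weinreb amide. The chelated tetrahedral adduct prevents over-addition, and because the ethyl CH2 is the only γ-site the methyl branch ends on C4.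

**Step 6**
Reactants: 9 dimethyl 2,2'-{[2,4,6-tris(benzyloxy)-5-butanoyl-1,3-phenylene]bis(methylene)}bis(4-methyl-3,5-dioxohexanoate); 10 N-methoxy-N-methylbutanamide
Product: 11 dimethyl 2,2'-{[2,4,6-tris(benzyloxy)-5-butanoyl-1,3-phenylene]bis(methylene)}bis(4-methyl-3,5,7-trioxodecanoate)
Conditions: LiN(iPr)2 (7.3 equiv), THF, −78 → 0 °C; 10 (2.4 equiv), −78 → −20 °C; cold 1 M HCl to pH 3–4; used at once
Reagents that add atoms: none
Why: Terminal acylation of a 3,5-diketo ester trianion (polyanion acylation): after C2 and C4 the methyl ketone carbon is deprotonated last and is the most nucleophilic site, and it is acylated by the butanoyl Weinreb amide. Enolisation at C2 keeps the ester of each arm from reacting, and the hindered aryl-ketone enolate is a far weaker nucleophile than the terminal carbanions.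

**Step 7**
Reactants: 11 dimethyl 2,2'-{[2,4,6-tris(benzyloxy)-5-butanoyl-1,3-phenylene]bis(methylene)}bis(4-methyl-3,5,7-trioxodecanoate)
Product: 13 1-{2,4,6-tris(benzyloxy)-3,5-bis[(3-butanoyl-2,4,6-trihydroxy-5-methylphenyl)methyl]phenyl}butan-1-one, via half-folded mono-cyclised triketo ester 12 (not isolated)
Conditions: NaOMe (10 equiv), degassed MeOH, Ar, 25 → 60 °C; then 1 M HCl, 0 °C
Reagents that add atoms: none
Why: Methoxide turns each arm into its polyenolate; C6, the central carbon of the C5/C7 diketone enolate, adds to the C1 ester carbonyl while C2 is protonated, and loss of methoxide gives a 2-acylcyclohexane-1,3,5-trione that enolises at once to the aromatic phenoxide. This is the intramolecular Claisen (Dieckmann-type) condensation known to convert 3,5,7-triketo esters into acylphloroglucinols, run here on two independent arms, the first closure giving 12 and the second 13. Each outer ring closes in a 6-exo-trig mode with the enolate double bond outside the new ring, forming the bond between the future butanoyl-bearing carbon and the carbinol carbon beside the bridge. No stereocentre is created, and the C2 and C4 centres of both chains disappear on aromatisation, so the whole tautomer and diastereomer mixture converges on one product. The selectivity required is C-acylation at C6 over aldol closure and over lactonisation to a 4-hydroxy-2-pyranone: attack of C2 on C7 would give a quaternary carbon that cannot aromatise and remains reversible, C8 is not activated by two carbonyls, and enol lactones are reopened by methoxide, so only the Claisen product leaves the equilibrium as a stabilised phenoxide. A methyl ester with NaOMe in MeOH makes ester exchange degenerate and avoids saponification to an acid that could no longer be acylated, while excess base keeps every 1,3-dicarbonyl unit enolised and protected from retro-Claisen cleavage. The benzyl ethers keep the central oxygens from forming lactones or chromenes with the arms and block base-induced exchange of the bridges; air is excluded because the phenoxides oxidise easily.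

**Step 8**
Reactants: 13 1-{2,4,6-tris(benzyloxy)-3,5-bis[(3-butanoyl-2,4,6-trihydroxy-5-methylphenyl)methyl]phenyl}butan-1-one
Product: 14 1-{2,4,6-tris(benzyloxy)-3,5-bis[(3-butanoyl-2,4-dihydroxy-6-methoxy-5-methylphenyl)methyl]phenyl}butan-1-one
Conditions: TMSCHN2 (2.1 equiv), MeOH–toluene, 0 → 20 °C
Reagents that add atoms: trimethylsilyldiazomethane, C[Si](C)(C)C=[N+]=[N-]
Why: Phenol O-methylation by a diazoalkane, which follows acidity: on each outer ring the hydroxyl para to the ketone is the most acidic (a vinylogous acid that cannot chelate), whereas the two ortho hydroxyls share the carbonyl as hydrogen-bond acceptor and are less acidic. Para-selective mono-methylation is usual for 3,5-dialkylated acylphloroglucinols, and the central ring has no free hydroxyl at this stage.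

**Step 9**
Reactants: 14 1-{2,4,6-tris(benzyloxy)-3,5-bis[(3-butanoyl-2,4-dihydroxy-6-methoxy-5-methylphenyl)methyl]phenyl}butan-1-one
Product: 15 1-{3,5-bis[(3-butanoyl-2,4-dihydroxy-6-methoxy-5-methylphenyl)methyl]-2,4,6-trihydroxyphenyl}butan-1-one (CNP0264591.0)
Conditions: H2 (1 atm), Pd/C (palladium on carbon, 10 wt% Pd), EtOAc–MeOH, 20 °C
Reagents that add atoms: none
Why: Hydrogenolysis of the three aryl benzyl ethers under neutral conditions, which leaves the chelated aryl ketones, the methyl ethers and the acid- and base-sensitive methylene bridges untouched.

## Compound list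

1 | phloroglucinol (benzene-1,3,5-triol) | Oc1cc(O)cc(O)c1 | starting material
2 | butanoyl chloride | CCCC(=O)Cl | starting material
3 | 1-(2,4,6-trihydroxyphenyl)butan-1-one | CCCC(=O)c1c(O)cc(O)cc1O | intermediate
4 | 1-[2,4,6-tris(benzyloxy)phenyl]butan-1-one | CCCC(=O)c1c(OCc2ccccc2)cc(OCc2ccccc2)cc1OCc1ccccc1 | intermediate
5 | 1-[2,4,6-tris(benzyloxy)-3,5-bis(chloromethyl)phenyl]butan-1-one | CCCC(=O)c1c(OCc2ccccc2)c(CCl)c(OCc2ccccc2)c(CCl)c1OCc1ccccc1 | intermediate
6 | methyl 3-oxopentanoate | CCC(=O)CC(=O)OC | starting material
7 | dimethyl 2,2'-{[2,4,6-tris(benzyloxy)-5-butanoyl-1,3-phenylene]bis(methylene)}bis(3-oxopentanoate), diastereomer mixture, stereocentres unassigned | CCCC(=O)c1c(OCc2ccccc2)c(CC(C(=O)OC)C(=O)CC)c(OCc2ccccc2)c(CC(C(=O)OC)C(=O)CC)c1OCc1ccccc1 | intermediate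
8 | N-methoxy-N-methylacetamide | CC(=O)N(C)OC | starting material
9 | dimethyl 2,2'-{[2,4,6-tris(benzyloxy)-5-butanoyl-1,3-phenylene]bis(methylene)}bis(4-methyl-3,5-dioxohexanoate), diastereomer and tautomer mixture | CCCC(=O)c1c(OCc2ccccc2)c(CC(C(=O)OC)C(=O)C(C)C(C)=O)c(OCc2ccccc2)c(CC(C(=O)OC)C(=O)C(C)C(C)=O)c1OCc1ccccc1 | intermediate
10 | N-methoxy-N-methylbutanamide | CCCC(=O)N(C)OC | starting material
11 | dimethyl 2,2'-{[2,4,6-tris(benzyloxy)-5-butanoyl-1,3-phenylene]bis(methylene)}bis(4-methyl-3,5,7-trioxodecanoate), diastereomer and tautomer mixture | CCCC(=O)c1c(OCc2ccccc2)c(CC(C(=O)OC)C(=O)C(C)C(=O)CC(=O)CCC)c(OCc2ccccc2)c(CC(C(=O)OC)C(=O)C(C)C(=O)CC(=O)CCC)c1OCc1ccccc1 | intermediate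
12 | methyl 2-({2,4,6-tris(benzyloxy)-3-butanoyl-5-[(3-butanoyl-2,4,6-trihydroxy-5-methylphenyl)methyl]phenyl}methyl)-4-methyl-3,5,7-trioxodecanoate, diastereomer and tautomer mixture | CCCC(=O)c1c(OCc2ccccc2)c(Cc2c(O)c(C(=O)CCC)c(O)c(C)c2O)c(OCc2ccccc2)c(CC(C(=O)OC)C(=O)C(C)C(=O)CC(=O)CCC)c1OCc1ccccc1 | intermediate (not isolated)
13 | 1-{2,4,6-tris(benzyloxy)-3,5-bis[(3-butanoyl-2,4,6-trihydroxy-5-methylphenyl)methyl]phenyl}butan-1-one | CCCC(=O)c1c(OCc2ccccc2)c(Cc2c(O)c(C(=O)CCC)c(O)c(C)c2O)c(OCc2ccccc2)c(Cc2c(O)c(C(=O)CCC)c(O)c(C)c2O)c1OCc1ccccc1 | intermediate
14 | 1-{2,4,6-tris(benzyloxy)-3,5-bis[(3-butanoyl-2,4-dihydroxy-6-methoxy-5-methylphenyl)methyl]phenyl}butan-1-one | CCCC(=O)c1c(OCc2ccccc2)c(Cc2c(O)c(C(=O)CCC)c(O)c(C)c2OC)c(OCc2ccccc2)c(Cc2c(O)c(C(=O)CCC)c(O)c(C)c2OC)c1OCc1ccccc1 | intermediate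
15 | 1-{3,5-bis[(3-butanoyl-2,4-dihydroxy-6-methoxy-5-methylphenyl)methyl]-2,4,6-trihydroxyphenyl}butan-1-one (CNP0264591.0, achiral) | CCCC(=O)c1c(O)c(Cc2c(O)c(C(=O)CCC)c(O)c(C)c2OC)c(O)c(Cc2c(O)c(C(=O)CCC)c(O)c(C)c2OC)c1O | target

## Step count and least certain steps

Total step count: 9. Longest linear sequence: 9 steps (1 → 15); all other fragments are purchased.

**Step 7 (key step).** The most likely failure is closure through the C5 enol oxygen (lactonisation) instead of through C6, or folding of only one arm, with slow base-induced chain cleavage or air oxidation of the phenoxides as background losses. The ester is hindered by the C2 substituent, so C-acylation may be slow. The fallback gives up ring construction and couples pre-formed outer rings. Purchased 2-methylbenzene-1,3,5-triol F1 would be C-acylated with 2 (AlCl3, PhNO2) to 1-(2,4,6-trihydroxy-3-methylphenyl)butan-1-one F2. Two equivalents of F2, as the sodium phenoxide in methanol (NaOMe, 0 °C), would then be C-benzylated at their single free ring carbon by the bis-chloride 5. The fallback sets out from 5 and rejoins the route at 13.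

**Step 3.** The risk is acid-induced loss of benzyl ethers, above all those ortho to the ketone, and intermolecular Friedel–Crafts coupling of a chloromethylated ring with unreacted arene. The fallback sets out from 3 and introduces the carbons at the aldehyde level. Vilsmeier–Haack diformylation (POCl3, DMF) would give 5-butanoyl-2,4,6-trihydroxybenzene-1,3-dicarbaldehyde F3. Benzylation (BnBr, K2CO3, DMF) would give 2,4,6-tris(benzyloxy)-5-butanoylbenzene-1,3-dicarbaldehyde F4. Selective reduction of the aldehydes (NaBH4, THF–MeOH, 0 °C) would give 1-[2,4,6-tris(benzyloxy)-3,5-bis(hydroxymethyl)phenyl]butan-1-one F5. SOCl2 with Et3N in CH2Cl2 at 0 °C would convert F5 into 5, where the route is rejoined.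

**Step 6.** The risk is incomplete formation of two trianions in one molecule, proton transfer from the amide to the terminal carbanion, and competing acylation of the aryl-ketone enolate. The fallback sets out from 7 and brings in C5–C10 in one dianion acylation. Purchased methyl 3-oxohexanoate F6 would be ketalised (ethane-1,2-diol, TsOH, toluene, reflux) to methyl (2-propyl-1,3-dioxolan-2-yl)acetate F7. The bis-dianion of 7, made as in step 5 with one more equivalent of LiN(iPr)2 per arm, would be acylated by F7 to the bis-ketal dimethyl 2,2'-{[2,4,6-tris(benzyloxy)-5-butanoyl-1,3-phenylene]bis(methylene)}bis[4-methyl-3,5-dioxo-6-(2-propyl-1,3-dioxolan-2-yl)hexanoate] F8. Cold aqueous HCl in THF would remove the ketals and return the route at 11.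

**Step 8.** The risk is poor site selectivity among six phenols: methylation at an ortho hydroxyl or over-methylation, since the para hydroxyl is flanked by two carbon substituents. The fallback sets out from 13 and replaces selective alkylation by chelation-controlled dealkylation. Exhaustive methylation (MeI, K2CO3, DMF, 50 °C) would give 1-{2,4,6-tris(benzyloxy)-3,5-bis[(3-butanoyl-2,4,6-trimethoxy-5-methylphenyl)methyl]phenyl}butan-1-one F9. BCl3 (CH2Cl2, −78 → 0 °C) would then cleave the four methyl ethers ortho to the outer ketones and the three benzyl ethers, leaving the two para methyl ethers. This rejoins the route at 15.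

## Further compounds

F1 | step 7 | 2-methylbenzene-1,3,5-triol | Cc1c(O)cc(O)cc1O
F2 | step 7 | 1-(2,4,6-trihydroxy-3-methylphenyl)butan-1-one | CCCC(=O)c1c(O)cc(O)c(C)c1O
F3 | step 3 | 5-butanoyl-2,4,6-trihydroxybenzene-1,3-dicarbaldehyde | CCCC(=O)c1c(O)c(C=O)c(O)c(C=O)c1O
F4 | step 3 | 2,4,6-tris(benzyloxy)-5-butanoylbenzene-1,3-dicarbaldehyde | CCCC(=O)c1c(OCc2ccccc2)c(C=O)c(OCc2ccccc2)c(C=O)c1OCc1ccccc1
F5 | step 3 | 1-[2,4,6-tris(benzyloxy)-3,5-bis(hydroxymethyl)phenyl]butan-1-one | CCCC(=O)c1c(OCc2ccccc2)c(CO)c(OCc2ccccc2)c(CO)c1OCc1ccccc1
F6 | step 6 | methyl 3-oxohexanoate | CCCC(=O)CC(=O)OC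
F7 | step 6 | methyl (2-propyl-1,3-dioxolan-2-yl)acetate | CCCC1(CC(=O)OC)OCCO1
F8 | step 6 | dimethyl 2,2'-{[2,4,6-tris(benzyloxy)-5-butanoyl-1,3-phenylene]bis(methylene)}bis[4-methyl-3,5-dioxo-6-(2-propyl-1,3-dioxolan-2-yl)hexanoate], diastereomer mixture | CCCC(=O)c1c(OCc2ccccc2)c(CC(C(=O)OC)C(=O)C(C)C(=O)CC2(CCC)OCCO2)c(OCc2ccccc2)c(CC(C(=O)OC)C(=O)C(C)C(=O)CC2(CCC)OCCO2)c1OCc1ccccc1
F9 | step 8 | 1-{2,4,6-tris(benzyloxy)-3,5-bis[(3-butanoyl-2,4,6-trimethoxy-5-methylphenyl)methyl]phenyl}butan-1-one | CCCC(=O)c1c(OCc2ccccc2)c(Cc2c(OC)c(C(=O)CCC)c(OC)c(C)c2OC)c(OCc2ccccc2)c(Cc2c(OC)c(C(=O)CCC)c(OC)c(C)c2OC)c1OCc1ccccc1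
A1 | alternative 1 | 1-{2,4-bis(benzyloxy)-3,5-bis{[2,4-bis(benzyloxy)-3-butanoyl-6-methoxy-5-methylphenyl]methyl}-6-hydroxyphenyl}butan-1-one | CCCC(=O)c1c(O)c(Cc2c(OCc3ccccc3)c(C(=O)CCC)c(OCc3ccccc3)c(C)c2OC)c(OCc2ccccc2)c(Cc2c(OCc3ccccc3)c(C(=O)CCC)c(OCc3ccccc3)c(C)c2OC)c1OCc1ccccc1
A2 | alternative 1 | 2,4-bis(benzyloxy)-3,5-bis{[2,4-bis(benzyloxy)-3-butanoyl-6-methoxy-5-methylphenyl]methyl}-6-(trimethylsilyl)phenyl trifluoromethanesulfonate | FC(F)(F)S(=O)(=O)Oc1c([Si](C)(C)C)c(Cc2c(OCc3ccccc3)c(C(=O)CCC)c(OCc3ccccc3)c(C)c2OC)c(OCc2ccccc2)c(Cc2c(OCc3ccccc3)c(C(=O)CCC)c(OCc3ccccc3)c(C)c2OC)c1OCc1ccccc1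
A3 | alternative 1 | butanoic acid | CCCC(=O)O
A4 | alternative 2 | 1,3,5-tris(benzyloxy)-2,4-bis[(3-butanoyl-2-ethoxy-4-hydroxy-6-methoxy-5-methylphenyl)methyl]benzene | O(Cc1ccccc1)c1cc(OCc2ccccc2)c(Cc2c(OCC)c(C(=O)CCC)c(O)c(C)c2OC)c(OCc2ccccc2)c1Cc1c(OCC)c(C(=O)CCC)c(O)c(C)c1OC
A5 | alternative 2 | 1,3,5-tris(benzyloxy)-2,4-bis[3,5-dimethoxy-4-methyl-5-(trimethylsilyloxy)penta-2,4-dien-1-yl]benzene, double-bond geometry unspecified | O(Cc1ccccc1)c1cc(OCc2ccccc2)c(CC=C(OC)C(C)=C(OC)O[Si](C)(C)C)c(OCc2ccccc2)c1CC=C(OC)C(C)=C(OC)O[Si](C)(C)C
A6 | alternative 2 | 1-ethoxyhex-1-yn-3-one | CCCC(=O)C#COCC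
A7 | alternative 3 | 1-{3,5-bis{[2,4-bis(benzyloxy)-3-butanoyl-6-methoxy-5-methylphenyl]methyl}-2,4,6-trihydroxyphenyl}butan-1-one | CCCC(=O)c1c(O)c(Cc2c(OCc3ccccc3)c(C(=O)CCC)c(OCc3ccccc3)c(C)c2OC)c(O)c(Cc2c(OCc3ccccc3)c(C(=O)CCC)c(OCc3ccccc3)c(C)c2OC)c1O
A8 | alternative 3 | methyl 2,4-bis{[2,4-bis(benzyloxy)-3-butanoyl-6-methoxy-5-methylphenyl]methyl}-3,5,7-trioxodecanoate, diastereomer mixture | CCCC(=O)CC(=O)C(Cc1c(OCc2ccccc2)c(C(=O)CCC)c(OCc2ccccc2)c(C)c1OC)C(=O)C(Cc1c(OCc2ccccc2)c(C(=O)CCC)c(OCc2ccccc2)c(C)c1OC)C(=O)OC
A9 | alternative 3 | 1-[2,6-bis(benzyloxy)-3-(bromomethyl)-4-methoxy-5-methylphenyl]butan-1-one | CCCC(=O)c1c(OCc2ccccc2)c(CBr)c(OC)c(C)c1OCc1ccccc1
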